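**Assumptions (one line each)**
- The target has no stereocentres. The C(CH3)2 of the chromene is not stereogenic, so there is no enantiomer issue.
- 2,4-Dihydroxyphenylacetic acid, phloroglucinol, allyl bromide, prenyl bromide, prenal and DMF-DMA are taken as commercial.

## Retrosynthetic overview
1. Kanzonol L comes from the 4'-O-allyl chromene isoflavone 12 by Pd-catalysed deallylation. The 2,2-dimethylchromene is made last from the 2'-OH and prenal. Once the A ring is blocked and the 4'-O is masked, the 2'-OH has only one free ortho carbon (C3'), so the pyran regiochemistry is fixed.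
2. Isoflavone 10 comes from the symmetric bis-prenyl deoxybenzoin 8 by one-carbon ring closure. The two OH groups flanking the ketone are equivalent, so the A-ring regiochemistry is automatic.
3. Deoxybenzoin 8 comes from 6 by double C-prenylation at two symmetry-equivalent carbons. Compound 6 comes from phloroglucinol (5) plus the aryl-acetic lactone 4.
4. The lactone acylation of phloroglucinol is the pivotal step. It breaks the D3h symmetry of a cheap feedstock and delivers the B ring with its 2'-oxygen already differentiated from the 4'-oxygen.
5. Rings are formed in this order: lactone, then the A–B ketone link, then the pyranone C ring, then the chromene ring.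

## Route

**Step 1**
Reactants: 1, 2,4-dihydroxyphenylacetic acid
Product: 2, 6-hydroxybenzofuran-2(3H)-one
Conditions: TsOH·H2O (5 mol %), toluene, reflux, Dean–Stark, 3 h
Reagents that add atoms: none
Why: An o-hydroxyarylacetic acid lactonises under acid catalysis (intramolecular Fischer esterification), which ties up the 2-oxygen and leaves only the 4-OH free.

**Step 2**
Reactants: 2, 6-hydroxybenzofuran-2(3H)-one; 3, allyl bromide
Product: 4, 6-(allyloxy)benzofuran-2(3H)-one
Conditions: 3 (1.1 equiv), K2CO3, acetone, 50 °C, 4 h
Reagents that add atoms: allyl bromide, C=CCBr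
Why: Williamson O-alkylation of the only free phenol gives a 4'-oxygen protecting group that is stable to acid, to base and to 130 °C pyridine, and that can be removed later by Pd(0).

**Step 3**
Reactants: 5, phloroglucinol; 4, 6-(allyloxy)benzofuran-2(3H)-one
Product: 6, 2-(4-allyloxy-2-hydroxyphenyl)-1-(2,4,6-trihydroxyphenyl)ethan-1-one
Conditions: BF3·OEt2 (neat), 70 °C, 3 h
Reagents that add atoms: none (BF3·OEt2 is not retained)
Why: Proposed new method: BF3 activates the aryl-ester-type lactone C=O, phloroglucinol attacks through carbon (all three ring carbons are equivalent, so there is no regiochemistry issue), and the phenoxide leaves, releasing the 2'-OH as the latent pyran oxygen. The closest known reactions are BF3-mediated acylation of phloroglucinol with arylacetic acids and Friedel–Crafts acylation with dihydrocoumarins. The chelated ketone product is deactivated toward a second acylation, and no stereocentre is formed.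

**Step 4**
Reactants: 6; 7, prenyl bromide
Product: 8, 2-(4-allyloxy-2-hydroxyphenyl)-1-(2,4,6-trihydroxy-3,5-bis(3-methylbut-2-enyl)phenyl)ethan-1-one
Conditions: 7 (2.3 equiv), KOH (2.6 equiv), MeOH/H2O 9:1, 0 °C to rt, 16 h
Reagents that add atoms: prenyl bromide, CC(C)=CCBr
Why: In protic base the most acidic A-ring phenolate undergoes ortho/para C-alkylation (phenolate C-alkylation, as used for acylphloroglucinols), and the two sites C3 and C5 are symmetry-equivalent, so the 6,8-diprenyl pattern is set without regiochemical ambiguity.

**Step 5**
Reactants: 8; 9, N,N-dimethylformamide dimethyl acetal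
Product: 10, 7-hydroxy-type isoflavone: 5,7,2'-trihydroxy-4'-allyloxy-6,8-bis(3-methylbut-2-enyl)isoflavone
Conditions: 9 (4 equiv), DMF, 90 °C, 6 h; then 1 M HCl, THF, rt, 20 min
Reagents that add atoms: DMF-DMA, CN(C)C(OC)OC (supplies C-2 of the isoflavone)
Why: Enaminone formation at the doubly activated CH2 followed by 6-endo oxa-Michael addition and elimination of HNMe2 closes the chromone. This is the standard deoxybenzoin-to-isoflavone route, and it is neutral-to-basic, so the prenyl groups are not cyclised. The B-ring 2'-OH can only close 5-endo, so benzofuran formation is disfavoured. The choice between the two equivalent flanking A-ring OH groups costs nothing because they are equivalent.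

**Step 6**
Reactants: 10; 11, 3-methylbut-2-enal (prenal)
Product: 12, 4'-O-allyl chromene isoflavone: 5,7-dihydroxy-6,8-bis(3-methylbut-2-enyl)-isoflavone with a 2'-O/3'-C(2,2-dimethyl-2H-pyrano) ring and 4'-OCH2CH=CH2
Conditions: 11 (3 equiv), pyridine, 130 °C, sealed tube, 20 h
Reagents that add atoms: prenal, CC(C)=CC=O
Why: Phenol–enal condensation (ortho hydroxyalkylation, dehydration to the o-quinone methide, then 6π-oxa-electrocyclisation) can only occur at C3', the sole ortho carbon of the 2'-OH. The A ring is blocked, 5-OH is chelated and 7-OH is flanked by two prenyls, so the 2,2-dimethylchromene forms on the correct oxygen and no stereocentre is generated.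

**Step 7**
Reactants: 12
Product: 13, Kanzonol L
Conditions: Pd(PPh3)4 (5 mol %), K2CO3 (3 equiv), MeOH, rt, 3 h
Reagents that add atoms: none
Why: Tsuji–Trost deallylation of the aryl allyl ether, with methoxide as the allyl acceptor, cleaves only the primary allyl ether; the C-prenyl groups and the tertiary allylic chromene ether are not ionised under these mild conditions.

## Compound list
1 | 2,4-dihydroxyphenylacetic acid | OC(=O)Cc1ccc(O)cc1O | starting material
2 | 6-hydroxybenzofuran-2(3H)-one | O=C1Cc2ccc(O)cc2O1 | intermediate
3 | allyl bromide | C=CCBr | starting material (reagent)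
4 | 6-(allyloxy)benzofuran-2(3H)-one | O=C1Cc2ccc(OCC=C)cc2O1 | intermediate
5 | phloroglucinol | Oc1cc(O)cc(O)c1 | starting material
6 | 2-(4-allyloxy-2-hydroxyphenyl)-1-(2,4,6-trihydroxyphenyl)ethanone | O=C(Cc1ccc(OCC=C)cc1O)c1c(O)cc(O)cc1O | intermediate
7 | prenyl bromide | CC(C)=CCBr | starting material (reagent)
8 | 3,5-bis-prenylated deoxybenzoin | O=C(Cc1ccc(OCC=C)cc1O)c1c(O)c(CC=C(C)C)c(O)c(CC=C(C)C)c1O | intermediate
9 | DMF dimethyl acetal | CN(C)C(OC)OC | starting material (reagent)
10 | 5,7,2'-trihydroxy-4'-allyloxy-6,8-diprenylisoflavone | CC(C)=CCc1c(O)c(CC=C(C)C)c2occ(-c3ccc(OCC=C)cc3O)c(=O)c2c1O | intermediate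
11 | prenal | CC(C)=CC=O | starting material (reagent)
12 | 4'-O-allyl Kanzonol L | CC(C)=CCc1c(O)c(CC=C(C)C)c2occ(-c3ccc(OCC=C)c4c3OC(C)(C)C=C4)c(=O)c2c1O | intermediate
13 | Kanzonol L (achiral, no stereocentres) | CC(C)=CCc1c(O)c(CC=C(C)C)c2occ(-c3ccc(O)c4c3OC(C)(C)C=C4)c(=O)c2c1O | target

## Totals
- Total steps: 7.
- Longest linear sequence: 7 (1 → 2 → 4 → 6 → 8 → 10 → 12 → 13). Phloroglucinol joins at step 3.

## Three steps most likely to fail, with fallbacks
1. **Step 4 (bis-C-prenylation).** Risks are mono/tri-prenylation, O-prenylation, and alkylation of the B-ring phenol or the α-CH2.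
   - Fallback: change the order. Make 2,4-diprenylphloroglucinol first (sequential C-prenylation of phloroglucinol), then acylate it at its only free carbon with lactone 4. This removes the competing B-ring nucleophile, but the prenylated ring must then survive the BF3 step and the closure.
2. **Step 6 (chromene formation).** Risks are low conversion, prenal polymerisation, and competing reaction at C5'.
   - Fallback: use a different chromene-forming disconnection. Alkylate the 2'-OH with 3-chloro-3-methylbut-1-yne (K2CO3/KI/CuI; 5-OH is chelated and 7-OH is hindered, so 2'-OH is the only reactive phenol), then heat in N,N-diethylaniline for propargyl Claisen rearrangement, [1,5]-H shift and 6π-electrocyclisation.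
3. **Step 3 (BF3 lactone acylation).** Risks are allyl ether cleavage or Claisen rearrangement under BF3, and low reactivity of the five-membered lactone.
   - Fallback: switch the 4'-protecting-group strategy. Use the 6-methoxy lactone, a Houben–Hoesch condensation of phloroglucinol with the corresponding o-hydroxyarylacetonitrile (ZnCl2, HCl), and replace step 7 with nucleophilic demethylation (NaSEt, DMF).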